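**Assumption:** the target has no stereocentre, so there is no enantiomer to control; it is made as the single achiral compound. Compounds 6–8 are racemic and their stereocentres are erased in step 4.

## Retrosynthetic overview

1. Target ⇐ hydrogenolysis of its 3',5'-di-O-benzyl ether.
2. That ether ⇐ C8–O bond formation on a 5-hydroxy-7-methoxyflavanonol: para-oxidation of the chelated phenol to the 5,8-quinone, which tautomerises by internal redox to the 5,8-dihydroxyflavonol and creates C2=C3 at the same time.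
3. Flavanonol ⇐ oxidative C–O cyclisation (O1–C2 and C3–OH) of a symmetric 2',6'-dihydroxychalcone, so ring closure poses no regiochemical choice.
4. Chalcone ⇐ Claisen–Schmidt union of 2',6'-dihydroxy-4'-methoxyacetophenone (ring A) with 3,5-bis(benzyloxy)-4-methoxybenzaldehyde (ring B, from the free diphenol).
5. Ring order: rings A and B are bought; ring C is closed in step 3 and brought to the pyranone level in step 4.

## Route

Step 1
Reactants: 1 3,5-dihydroxy-4-methoxybenzaldehyde; 2 benzyl bromide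
Product: 3 3,5-bis(benzyloxy)-4-methoxybenzaldehyde
Conditions: BnBr (2.3 equiv), K2CO3 (3 equiv), DMF, 60 °C, 6 h
Reagents that add atoms: benzyl bromide, BrCc1ccccc1
Why: Williamson ether synthesis, in which the two phenoxides formed by K2CO3 displace bromide from benzyl bromide by SN2 and the aldehyde has no acidic α-hydrogen to interfere.

Step 2
Reactants: 4 1-(2,6-dihydroxy-4-methoxyphenyl)ethanone (2',6'-dihydroxy-4'-methoxyacetophenone); 3 3,5-bis(benzyloxy)-4-methoxybenzaldehyde
Product: 5 (E)-3-[3,5-bis(benzyloxy)-4-methoxyphenyl]-1-(2,6-dihydroxy-4-methoxyphenyl)prop-2-en-1-one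
Conditions: KOH (50% aq, 12 equiv), EtOH/THF, rt, 48 h; then 1 M HCl, 0 °C
Reagents that add atoms: none
Why: Claisen–Schmidt (crossed aldol) condensation, in which the methyl ketone enolate of 4 adds to the non-enolisable aldehyde 3 and E1cB loss of water gives the conjugated E-enone, the benzyl ethers being inert to alkali.

Step 3
Reactants: 5 (E)-3-[3,5-bis(benzyloxy)-4-methoxyphenyl]-1-(2,6-dihydroxy-4-methoxyphenyl)prop-2-en-1-one
Product: 6 rac-(2R,3R)-2-[3,5-bis(benzyloxy)-4-methoxyphenyl]-3,5-dihydroxy-7-methoxy-2,3-dihydro-4H-chromen-4-one (trans flavanonol)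
Conditions: 30% H2O2 (2.5 equiv), NaOH (2 M aq, 3 equiv), MeOH, 0 °C, 2 h; then 1 M HCl
Reagents that add atoms: hydrogen peroxide, OO
Why: Algar–Flynn–Oyamada oxidative cyclisation held at the flavanonol stage by the low temperature, in which one of the two symmetry-equivalent phenoxides closes 6-endo onto the β-carbon while the α-carbon takes oxygen from HOO−, and the epimerisable C3 settles trans-diequatorial to the 2-aryl group, so 6 is the racemic trans diastereomer.

Step 4
Reactants: 6 rac-(2R,3R)-2-[3,5-bis(benzyloxy)-4-methoxyphenyl]-3,5-dihydroxy-7-methoxy-2,3-dihydro-4H-chromen-4-one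
Product: 9 2-[3,5-bis(benzyloxy)-4-methoxyphenyl]-3,5,8-trihydroxy-7-methoxy-4H-chromen-4-one, via hydroquinone 7 (not isolated), via acylquinone 8 (not isolated)
Conditions: PhI(OCOCF3)2 (2.05 equiv), MeCN/H2O (4:1), 0 °C, 1 h; then argon, 0 °C to 25 °C, 3 h
Reagents that add atoms: water, O
Why: Proposed new method: the trivalent iodine reagent binds the 5-OH and water adds at the para carbon C8 (the dienone so formed is cross-conjugated and stabilised as a vinylogous ester by both the 7-OMe and the ring oxygen), giving hydroquinone 7, which a second equivalent oxidises to acylquinone 8; the CF3CO2H set free then enolises the α-hydroxy ketone at C3 to an enediol that reduces the attached quinone by proton shifts, and the resulting 3,4-dione enolises towards C2, so C2=C3 is formed without external oxidant and both stereocentres vanish; the closest known reactions are the PhI(OCOCF3)2 oxidation of para-unsubstituted phenols to para-quinones and the internal-redox tautomerisation of 2-(1-hydroxyalkyl)quinones to acylhydroquinones, neither demonstrated on a flavanonol.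

Step 5
Reactants: 9 2-[3,5-bis(benzyloxy)-4-methoxyphenyl]-3,5,8-trihydroxy-7-methoxy-4H-chromen-4-one
Product: 10 2-(3,5-dihydroxy-4-methoxyphenyl)-3,5,8-trihydroxy-7-methoxy-4H-chromen-4-one (target)
Conditions: H2 (1 atm), 10% Pd/C, THF/MeOH (1:1), rt, 4 h; filtered and concentrated under argon
Reagents that add atoms: none
Why: Catalytic hydrogenolysis of the two benzyl aryl ethers over Pd/C, which leaves the flavonol enone and the methyl ethers untouched and also returns any over-oxidised 5,8-quinone to the hydroquinone.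

## Compound list

1 | 3,5-dihydroxy-4-methoxybenzaldehyde | COc1c(O)cc(C=O)cc1O | starting material
2 | benzyl bromide | BrCc1ccccc1 | starting material
3 | 3,5-bis(benzyloxy)-4-methoxybenzaldehyde | COc1c(OCc2ccccc2)cc(C=O)cc1OCc1ccccc1 | intermediate
4 | 1-(2,6-dihydroxy-4-methoxyphenyl)ethanone | CC(=O)c1c(O)cc(OC)cc1O | starting material
5 | (E)-3-[3,5-bis(benzyloxy)-4-methoxyphenyl]-1-(2,6-dihydroxy-4-methoxyphenyl)prop-2-en-1-one | COc1cc(O)c(C(=O)/C=C/c2cc(OCc3ccccc3)c(OC)c(OCc3ccccc3)c2)c(O)c1 | intermediate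
6 | rac-(2R,3R)-2-[3,5-bis(benzyloxy)-4-methoxyphenyl]-3,5-dihydroxy-7-methoxy-2,3-dihydro-4H-chromen-4-one (racemic trans; one enantiomer drawn) | COc1cc(O)c2C(=O)[C@H](O)[C@@H](c3cc(OCc4ccccc4)c(OC)c(OCc4ccccc4)c3)Oc2c1 | intermediate
7 | rac-(2R,3R)-2-[3,5-bis(benzyloxy)-4-methoxyphenyl]-3,5,8-trihydroxy-7-methoxy-2,3-dihydro-4H-chromen-4-one (hydroquinone; racemic trans; one enantiomer drawn) | COc1cc(O)c2C(=O)[C@H](O)[C@@H](c3cc(OCc4ccccc4)c(OC)c(OCc4ccccc4)c3)Oc2c1O | intermediate
8 | rac-(2R,3R)-2-[3,5-bis(benzyloxy)-4-methoxyphenyl]-3-hydroxy-7-methoxy-2,3-dihydro-4H-chromene-4,5,8-trione (acylquinone; racemic trans; one enantiomer drawn) | COC1=CC(=O)C2=C(C1=O)O[C@H](c3cc(OCc4ccccc4)c(OC)c(OCc4ccccc4)c3)[C@@H](O)C2=O | intermediate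
9 | 2-[3,5-bis(benzyloxy)-4-methoxyphenyl]-3,5,8-trihydroxy-7-methoxy-4H-chromen-4-one | COc1cc(O)c2c(=O)c(O)c(-c3cc(OCc4ccccc4)c(OC)c(OCc4ccccc4)c3)oc2c1O | intermediate
10 | 2-(3,5-dihydroxy-4-methoxyphenyl)-3,5,8-trihydroxy-7-methoxy-4H-chromen-4-one | COc1cc(O)c2c(=O)c(O)c(-c3cc(O)c(OC)c(O)c3)oc2c1O | target

## Step count and risks

Total step count: 5. Longest linear sequence: 5 steps (1 → 3 → 5 → 6 → 9 → 10).

**Step 4 (proposed new step, highest risk).** The chelated, acyl-substituted 5-OH may oxidise sluggishly, water may add at C6 instead of C8, or quinone 8 may decompose before it tautomerises. The fallback uses known chemistry only, sets out from 6 and comes back at 10. Dehydrogenate 6 with I2/KOAc in AcOH at reflux to the flavonol 2-[3,5-bis(benzyloxy)-4-methoxyphenyl]-3,5-dihydroxy-7-methoxy-4H-chromen-4-one F5. Benzylate its 3-OH selectively (BnBr, K2CO3, acetone, reflux; the chelated 5-OH stays free) to 3-(benzyloxy)-2-[3,5-bis(benzyloxy)-4-methoxyphenyl]-5-hydroxy-7-methoxy-4H-chromen-4-one F6. Elbs persulfate oxidation (K2S2O8, aq. KOH/pyridine, 0–20 °C), which attacks para to the phenoxide, gives potassium 3-(benzyloxy)-2-[3,5-bis(benzyloxy)-4-methoxyphenyl]-5-hydroxy-7-methoxy-4-oxo-4H-chromen-8-yl sulfate F7. Hydrolyse this (2 M HCl, Na2SO3, 80 °C) to 3-(benzyloxy)-2-[3,5-bis(benzyloxy)-4-methoxyphenyl]-5,8-dihydroxy-7-methoxy-4H-chromen-4-one F8. Hydrogenolysis under the conditions of step 5 removes all three benzyl groups and gives 10.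

**Step 3.** Aurone formation or over-oxidation to the flavonol may compete because of the second ortho-oxygen on ring A. The fallback sets out from 5 and comes back at 6. Cyclise 5 (NaOAc, EtOH, reflux) to the flavanone rac-2-[3,5-bis(benzyloxy)-4-methoxyphenyl]-5-hydroxy-7-methoxy-2,3-dihydro-4H-chromen-4-one F3. Soft enolisation (TMSOTf, Et3N, CH2Cl2, 0 °C) gives the bis-silyl enol ether rac-2-[3,5-bis(benzyloxy)-4-methoxyphenyl]-7-methoxy-4,5-bis(trimethylsilyloxy)-2H-chromene F4. Rubottom oxidation (dimethyldioxirane, acetone, −20 °C, anti to the 2-aryl group; then 1 M HCl/MeOH) gives the trans flavanonol 6.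

**Step 2.** The doubly deprotonated acetophenone 4 is a poor enolate precursor, so conversion may stall. The fallback sets out from 4 and comes back at 5. Protect 4 (MOMCl, NaH, DMF) as 1-[4-methoxy-2,6-bis(methoxymethoxy)phenyl]ethanone F1. Condense F1 with 3 (KOH, EtOH, rt) to (E)-3-[3,5-bis(benzyloxy)-4-methoxyphenyl]-1-[4-methoxy-2,6-bis(methoxymethoxy)phenyl]prop-2-en-1-one F2. Cleave the acetals (3 M HCl, MeOH, 50 °C) to return chalcone 5; any flavanone formed alongside reopens to 5 in the alkaline medium of step 3.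

## Further compounds

F1 | step 2 | 1-[4-methoxy-2,6-bis(methoxymethoxy)phenyl]ethanone | CC(=O)c1c(OCOC)cc(OC)cc1OCOC
F2 | step 2 | (E)-3-[3,5-bis(benzyloxy)-4-methoxyphenyl]-1-[4-methoxy-2,6-bis(methoxymethoxy)phenyl]prop-2-en-1-one | COCOc1cc(OC)cc(OCOC)c1C(=O)/C=C/c1cc(OCc2ccccc2)c(OC)c(OCc2ccccc2)c1
F3 | step 3 | rac-2-[3,5-bis(benzyloxy)-4-methoxyphenyl]-5-hydroxy-7-methoxy-2,3-dihydro-4H-chromen-4-one (racemic; 2S enantiomer drawn) | COc1cc(O)c2C(=O)C[C@@H](c3cc(OCc4ccccc4)c(OC)c(OCc4ccccc4)c3)Oc2c1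
F4 | step 3 | rac-2-[3,5-bis(benzyloxy)-4-methoxyphenyl]-7-methoxy-4,5-bis(trimethylsilyloxy)-2H-chromene (racemic; 2S enantiomer drawn) | COc1cc(O[Si](C)(C)C)c2C(O[Si](C)(C)C)=C[C@@H](c3cc(OCc4ccccc4)c(OC)c(OCc4ccccc4)c3)Oc2c1
F5 | step 4 | 2-[3,5-bis(benzyloxy)-4-methoxyphenyl]-3,5-dihydroxy-7-methoxy-4H-chromen-4-one | COc1cc(O)c2c(=O)c(O)c(-c3cc(OCc4ccccc4)c(OC)c(OCc4ccccc4)c3)oc2c1
F6 | step 4 | 3-(benzyloxy)-2-[3,5-bis(benzyloxy)-4-methoxyphenyl]-5-hydroxy-7-methoxy-4H-chromen-4-one | COc1cc(O)c2c(=O)c(OCc3ccccc3)c(-c3cc(OCc4ccccc4)c(OC)c(OCc4ccccc4)c3)oc2c1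
F7 | step 4 | potassium 3-(benzyloxy)-2-[3,5-bis(benzyloxy)-4-methoxyphenyl]-5-hydroxy-7-methoxy-4-oxo-4H-chromen-8-yl sulfate | COc1cc(O)c2c(=O)c(OCc3ccccc3)c(-c3cc(OCc4ccccc4)c(OC)c(OCc4ccccc4)c3)oc2c1OS(=O)(=O)[O-].[K+]
F8 | step 4 | 3-(benzyloxy)-2-[3,5-bis(benzyloxy)-4-methoxyphenyl]-5,8-dihydroxy-7-methoxy-4H-chromen-4-one | COc1cc(O)c2c(=O)c(OCc3ccccc3)c(-c3cc(OCc4ccccc4)c(OC)c(OCc4ccccc4)c3)oc2c1O
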